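Assumption: natural-source (2E,7R,11R)-phytol (single stereoisomer, chlorophyll-derived) and 3-bromo-5-methylanisole are treated as catalogue chemicals.

## Retrosynthetic overview
- The target comes from its 6-O-methyl ether. The arene is bought, so the dihydropyran is the only ring built, and it is closed last.
- The ring is closed at the aryl C8a–O bond by intramolecular Pd C–O coupling. The C2–O bond is never broken, so the tertiary carbinol configuration carries over with retention.
- The aryl bromide needed for that coupling comes from para-selective bromination of a 3,5-dialkylanisole.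
- The C4–C4a bond comes from hydroboration and B-alkyl Suzuki coupling of (3R)-isophytol with 3-bromo-5-methylanisole.
- (3R)-Isophytol comes from reductive 1,3-transposition of (2R,3R)-epoxyphytol, made by Sharpless epoxidation of phytol. This sets C2, while 4'R and 8'R come from the chiral pool.

## Route

**Step 1**
- Reactants: 1, natural phytol, (2E,7R,11R)-3,7,11,15-tetramethylhexadec-2-en-1-ol
- Product: 2, (2R,3R,7R,11R)-2,3-epoxy-3,7,11,15-tetramethylhexadecan-1-ol (CH2OH and 3-CH3 cis on the oxirane)
- Conditions: Ti(OiPr)4 (10 mol %), D-(−)-DIPT (12 mol %), t-BuOOH (2 equiv, decane), 4 Å MS, CH2Cl2, −20 °C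
- Reagents that add atoms: tert-butyl hydroperoxide, CC(C)(C)OO
- Why: In this Katsuki–Sharpless asymmetric epoxidation, D-(−)-tartrate gives the (2R,3R) epoxide of an E-trisubstituted allylic alcohol (geraniol gives 2S,3S with L-(+)-tartrate), which sets the future chroman C2 as R under reagent control (dr ≥ 95:5 expected) and leaves C7 and C11 untouched.

**Step 2**
- Reactants: 2, (2R,3R,7R,11R)-2,3-epoxyphytol
- Product: 3, (2S,3R,7R,11R)-2,3-epoxy-1-iodo-3,7,11,15-tetramethylhexadecane (same geometry as 2; the C2 descriptor changes only because CH2I now outranks C3)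
- Conditions: I2, PPh3, imidazole, THF, 0 °C; short silica plug, used directly
- Reagents that add atoms: iodine, II
- Why: This Appel/Garegg–Samuelsson iodination is an SN2 reaction at the primary carbon, and the imidazole buffer protects the acid-sensitive trisubstituted epoxide and both of its stereocentres.

**Step 3**
- Reactants: 3, (2S,3R,7R,11R)-2,3-epoxy-1-iodophytane
- Product: 4, (3R,7R,11R)-3,7,11,15-tetramethylhexadec-1-en-3-ol ((3R)-isophytol)
- Conditions: activated Zn dust, EtOH, reflux (neutral work-up)
- Reagents that add atoms: none
- Why: In this reductive β-elimination of a 2,3-epoxy iodide (epoxy alcohol to allylic alcohol 1,3-transposition), zinc inserts into C–I and expels the C2–O bond, so the C3–O bond is never broken and 3R is retained.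

**Step 4**
- Reactants: 4, (3R,7R,11R)-isophytol; 5, 3-bromo-5-methylanisole (1-bromo-3-methoxy-5-methylbenzene)
- Product: 6, (3R,7R,11R)-1-(3-methoxy-5-methylphenyl)-3,7,11,15-tetramethylhexadecan-3-ol
- Conditions: 9-BBN-H (2.5 equiv), THF, 0 °C to rt; then 5, PdCl2(dppf) (5 mol %), aq K3PO4 (3 equiv), THF/DMF, 65 °C
- Reagents that add atoms: none
- Why: Anti-Markovnikov hydroboration of the vinyl group next to a quaternary carbon, followed by B-alkyl Suzuki–Miyaura coupling, forms the C4–C4a bond using only the aryl group of 5 and one H from 9-BBN; the extra 9-BBN covers the free OH, the borinate hydrolyses in the aqueous base, and no bond to the stereocentre changes.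

**Step 5**
- Reactants: 6, (3R,7R,11R)-1-(3-methoxy-5-methylphenyl)-3,7,11,15-tetramethylhexadecan-3-ol
- Product: 7, (3R,7R,11R)-1-(2-bromo-5-methoxy-3-methylphenyl)-3,7,11,15-tetramethylhexadecan-3-ol
- Conditions: NBS (1.0 equiv), MeCN, 0 °C to rt, dark
- Reagents that add atoms: N-bromosuccinimide, O=C1CCC(=O)N1Br
- Why: In this electrophilic aromatic bromination, NBS/MeCN brominates 3,5-dialkylanisoles para to OMe (3,5-dimethylanisole gives the 4-bromide), which places Br at the future C8a; the saturated chain and tertiary alcohol are inert.

**Step 6**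
- Reactants: 7, (3R,7R,11R)-1-(2-bromo-5-methoxy-3-methylphenyl)-3,7,11,15-tetramethylhexadecan-3-ol
- Product: 8, (2R,4'R,8'R)-δ-tocopherol methyl ether, (2R)-6-methoxy-2,8-dimethyl-2-[(4R,8R)-4,8,12-trimethyltridecyl]chroman
- Conditions: Pd(OAc)2 (5 mol %), 2-(di-tert-butylphosphino)-1,1'-binaphthyl (6 mol %), Cs2CO3 (1.5 equiv), toluene, 90 °C
- Reagents that add atoms: none
- Why: In this intramolecular Buchwald–Hartwig-type C–O coupling, the tertiary alkoxide has no carbinol H for β-hydride elimination and the new bond is aryl–O, so the 3R carbinol becomes 2R with strict retention.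

**Step 7**
- Reactants: 8, (2R,4'R,8'R)-δ-tocopherol methyl ether
- Product: 9, (2R,4'R,8'R)-δ-tocopherol (target)
- Conditions: NaSEt (5 equiv), DMF, 130 °C, Ar; then aq NH4Cl
- Reagents that add atoms: none
- Why: Thiolate demethylation of the aryl methyl ether is an SN2 attack that can only occur at the unhindered O–CH3 carbon, so no Lewis acid is present to ionise the tertiary C2–O bond and C2 cannot epimerise.

## Compound list
1 | natural phytol, (2E,7R,11R) | OC/C=C(\C)CCC[C@H](C)CCC[C@H](C)CCCC(C)C | starting material
2 | (2R,3R,7R,11R)-2,3-epoxyphytol | O1[C@](C)(CCC[C@H](C)CCC[C@H](C)CCCC(C)C)[C@H]1CO | intermediate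
3 | (2S,3R,7R,11R)-2,3-epoxy-1-iodophytane | O1[C@](C)(CCC[C@H](C)CCC[C@H](C)CCCC(C)C)[C@H]1CI | intermediate
4 | (3R,7R,11R)-isophytol | O[C@](C)(CCC[C@H](C)CCC[C@H](C)CCCC(C)C)C=C | intermediate
5 | 3-bromo-5-methylanisole | COc1cc(C)cc(Br)c1 | starting material
6 | (3R,7R,11R)-1-(3-methoxy-5-methylphenyl)-3,7,11,15-tetramethylhexadecan-3-ol | O[C@](C)(CCC[C@H](C)CCC[C@H](C)CCCC(C)C)CCc1cc(C)cc(OC)c1 | intermediate
7 | (3R,7R,11R)-1-(2-bromo-5-methoxy-3-methylphenyl)-3,7,11,15-tetramethylhexadecan-3-ol | O[C@](C)(CCC[C@H](C)CCC[C@H](C)CCCC(C)C)CCc1cc(OC)cc(C)c1Br | intermediate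
8 | (2R,4'R,8'R)-δ-tocopherol methyl ether | Cc1cc(OC)cc2c1O[C@](C)(CCC[C@H](C)CCC[C@H](C)CCCC(C)C)CC2 | intermediate
9 | (2R,4'R,8'R)-δ-tocopherol | Cc1cc(O)cc2c1O[C@](C)(CCC[C@H](C)CCC[C@H](C)CCCC(C)C)CC2 | target

## Totals
- Total step count: 7 (six operations if Steps 2 and 3 are telescoped).
- Longest linear sequence: 7, from phytol. Compound 5 is purchased and enters at Step 4.

## Three steps most likely to fail

1. **Step 6.** The bromide is di-ortho-substituted and electron-rich, so C–O reductive elimination may be slow and hydrodebromination may compete.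
   - Fallback: close the ring through the quinone instead.
   - Use 1-bromo-2,5-dimethoxy-3-methylbenzene in Step 4. It is made from 4-methoxy-2-methylphenol by ortho-bromination and O-methylation.
   - Oxidise the coupled product with CAN to δ-tocopherylquinone, then hydrogenate to the hydroquinone.
   - Cyclodehydrate with acid via the hemiketal. Retention at C2 is expected by analogy with the α-series but is untested here, so check the C2 epimer ratio by chiral HPLC.
   - This replaces Steps 5–7.

2. **Step 4.** The free tertiary allylic alcohol may give sluggish transmetalation or protodeboronation in the hydroboration/Suzuki sequence.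
   - Fallback: bypass 3 and 4 and reverse the polarity of the coupling.
   - Open epoxide 2 with Red-Al to the (3R)-1,3-diol and tosylate the primary OH selectively.
   - Couple the tosylate with excess aryl Grignard from 5 under Li2CuCl4 catalysis (Kochi-type sp3–sp2 coupling) to reach 6.

3. **Step 5.** Bromination may give ortho/para mixtures or overbromination.
   - Fallback: buy the halogen already in place as 4-bromo-3,5-dimethylanisole.
   - Monobrominate one benzylic CH3 (Wohl–Ziegler) and convert the product to the benzylic zinc/copper reagent.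
   - Use it to open (R)-2-methyl-2-[(4R,8R)-4,8,12-trimethyltridecyl]oxirane at the CH2 terminus, which gives 7 directly.
   - The oxirane comes from (6R,10R)-phytone, obtained by oxidative cleavage of 1, followed by catalytic asymmetric Corey–Chaykovsky methylenation.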